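**Retrosynthetic overview** (labdane numbering: ring A = C1–C5, C10; ring B = C5–C10; C17 on C8; C20 on C10)

1. Endgame: the (Z)-cinnamate comes from Lindlar reduction of a phenylpropiolate on O15; C13 comes from asymmetric hydrogenation of an alkylidene butyrolactone made by cross-metathesis at a C9 allyl group; the C6 carbonyl of the key product is removed by allylic hydrogenolysis.
2. Key disconnection: ring B is a 3-methylcyclohexene in which C5 and C7 both flank C6, while C10 and C8 are 1,3-related through C9. With a ketone at C6 (extra oxidation level), C5 and C7 are the two α-carbons of one carbonyl and C10=C9–C8(=O) is an enone, so C5–C10 and C7=C8 cleave back to the acyclic ene-dione 12.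
3. Ring order: ring A closes first (C5–C10, aza-ene Michael addition of a 1-phenylethylamine enamine), ring B second (C7=C8, enamine aldol condensation), in the same flask. The bought amine sets C10, the (E)-alkene relays C9, and equilibration gives the trans C5.
4. 12 comes from mesityl oxide (C4–C7 and the gem-dimethyl group), allyltrimethylsilane (C1–C3) and 3-allylpentane-2,4-dione (C8–C12, C17, C20) through a Sakurai addition and a stereoretentive B-alkyl Suzuki coupling of an (E)-enol triflate.

Key step: step 7

Remark on the chemistry: the antipode written for each chiral controller ((R)-1-phenylethylamine in step 7, (R)-BINAP in step 10) is the one expected by analogy to give the drawn configuration; should a first run show the opposite sense, the mirror-image controller, equally available, is used.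

**Step 1**
Reactants: 1 mesityl oxide (4-methylpent-3-en-2-one); 2 allyltrimethylsilane
Product: 3 4,4-dimethylhept-6-en-2-one
Conditions: TiCl4 (1.1 equiv), CH2Cl2, −78 °C; then H2O
Reagents that add atoms: none
Why: Hosomi–Sakurai conjugate allylation of the TiCl4-activated β,β-disubstituted enone should install the gem-dimethyl quaternary carbon C4 together with C3–C1; no stereocentre is formed.

**Step 2**
Reactants: 3 4,4-dimethylhept-6-en-2-one
Product: 4 2-(2,2-dimethylpent-4-en-1-yl)-2-methyl-1,3-dioxolane
Conditions: HOCH2CH2OH, p-TsOH (cat.), toluene, reflux, water separator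
Reagents that add atoms: ethylene glycol, OCCO
Why: Acid-catalysed ketalisation with azeotropic removal of water masks the C6 ketone against the borane and the base of step 5; the terminal alkene is inert.

**Step 3**
Reactants: 5 pentane-2,4-dione; 6 allyl bromide
Product: 7 3-(prop-2-en-1-yl)pentane-2,4-dione
Conditions: K2CO3, acetone, reflux
Reagents that add atoms: none
Why: C-allylation of the potassium enolate of a 1,3-diketone is a standard SN2 alkylation; any diallylated material is removed by distillation.

**Step 4**
Reactants: 7 3-(prop-2-en-1-yl)pentane-2,4-dione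
Product: 8 (2E)-4-oxo-3-(prop-2-en-1-yl)pent-2-en-2-yl trifluoromethanesulfonate
Conditions: Tf2O, aq. Me4NOH, toluene, 0 °C
Reagents that add atoms: trifluoromethanesulfonic anhydride, O=S(=O)(OS(=O)(=O)C(F)(F)F)C(F)(F)F
Why: O-Triflation of the non-chelated tetramethylammonium enolate should place the triflate anti to the remaining acetyl group (E), which fixes the alkene geometry later translated into C9.

**Step 5**
Reactants: 4 2-(2,2-dimethylpent-4-en-1-yl)-2-methyl-1,3-dioxolane; 9 9-borabicyclo[3.3.1]nonane (9-BBN); 8 (E)-enol triflate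
Product: 11 (3E)-4,8,8-trimethyl-9-(2-methyl-1,3-dioxolan-2-yl)-3-(prop-2-en-1-yl)non-3-en-2-one, via alkylborane 10 (not isolated)
Conditions: 9-BBN, THF, 0 → 25 °C; then 8, PdCl2(dppf) (5 mol %), K3PO4, DMF/THF/H2O, 25–40 °C
Reagents that add atoms: none
Why: Anti-Markovnikov hydroboration of the terminal alkene followed by B-alkyl Suzuki–Miyaura coupling with the vinylogous acyl triflate proceeds with retention of alkene geometry and should give the (E)-tetrasubstituted enone.

**Step 6**
Reactants: 11 ketal enone
Product: 12 (3E)-4,8,8-trimethyl-3-(prop-2-en-1-yl)undec-3-ene-2,10-dione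
Conditions: PPTS (cat.), acetone/H2O, 50 °C
Reagents that add atoms: water, O
Why: Mild acid-catalysed hydrolysis of the dioxolane releases the C6 methyl ketone without disturbing the enone geometry or the allyl group.

**Step 7**
Reactants: 12 (3E)-4,8,8-trimethyl-3-(prop-2-en-1-yl)undec-3-ene-2,10-dione; 13 (R)-1-phenylethylamine
Product: 17 bicyclic enone (4S,4aR,8aS)-3,4a,8,8-tetramethyl-4-(prop-2-en-1-yl)-4a,5,6,7,8,8a-hexahydronaphthalen-1(4H)-one, via ketimine 14 (not isolated), via cyclohexyl ketimine 15 (not isolated), via bicyclic azadiene 16 (not isolated)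
Conditions: 13 (1.2 equiv), PhCO2H (20 mol %), 4 Å MS, toluene, 25 → 100 °C; then 10% aq. AcOH/THF, 25 °C
Reagents that add atoms: water, O
Why: Proposed new method: the amine condenses with the unconjugated C6 ketone to ketimine 14, whose secondary enamine tautomer on the C5 side adds to C10 of the (E)-enone in an intramolecular aza-ene (Michael-type) transition state that delivers N–H to C9 on the same face (ring A, 6-exo-trig) and gives 15; the C6 imine then tautomerises to the C7 enamine, which attacks the C8 ketone (ring B, 6-(enolendo)-exo-trig) and loses water to azadiene 16, hydrolysed to 17 on work-up. The closest known reaction types are the Michael addition of chiral 1-phenylethylamine ketimines to electron-poor alkenes (also intramolecular) and amine-mediated Robinson-type aldol condensations; an enone acceptor that is tetrasubstituted and becomes the quaternary carbon has not been shown. C10 is controlled by the auxiliary, whose phenyl group shields one enamine face in the compact bicyclic transition state; C9 follows from the suprafacial C–C/C–H addition across the (E)-alkene; C5 ends trans to the angular methyl by imine–enamine equilibration to the diequatorial cyclohexane and the more stable trans-fused enone. The step needs Michael regioselectivity (C5 and not C7), secured by ring size (six- against eight-membered), and aldol regioselectivity (C7 onto C8 and not the acetyl methyl onto C6), secured by the nitrogen that stays on C6 and by the neopentyl shielding of C6.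

**Step 8**
Reactants: 17 bicyclic enone
Product: 18 (1S,4aS,8aS)-2,5,5,8a-tetramethyl-1-(prop-2-en-1-yl)-1,4,4a,5,6,7,8,8a-octahydronaphthalene
Conditions: LiAlH4, AlCl3 (1:3), Et2O, 0 °C → reflux
Reagents that add atoms: none
Why: Chloroalane (mixed hydride) hydrogenolysis of an enone: 1,2-reduction, ionisation of the allylic aluminium alkoxide and hydride capture at the secondary terminus C6 from the open α-face should keep the more substituted C7=C8 alkene, as in the conversion of steroidal 4-en-3-ones into 4-enes; C5, C9 and C10 are untouched.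

**Step 9**
Reactants: 18 diene; 19 α-methylene-γ-butyrolactone (3-methylidenedihydrofuran-2(3H)-one)
Product: 20 (3E)-3-{2-[(1S,4aS,8aS)-2,5,5,8a-tetramethyl-1,4,4a,5,6,7,8,8a-octahydronaphthalen-1-yl]ethylidene}dihydrofuran-2(3H)-one
Conditions: second-generation Grubbs catalyst [RuCl2(=CHPh)(H2IMes)(PCy3)] (5 mol %), 2,6-dichloro-1,4-benzoquinone (10 mol %), CH2Cl2, 40 °C
Reagents that add atoms: none
Why: Olefin cross-metathesis between the terminal allyl alkene and the 1,1-disubstituted alkene of the lactone should give the thermodynamically preferred E-alkylidene lactone; the trisubstituted ring alkene does not react and the quinone suppresses ruthenium-hydride isomerisation of the methylene lactone.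

**Step 10**
Reactants: 20 alkylidene lactone
Product: 21 (3S)-3-{2-[(1S,4aS,8aS)-2,5,5,8a-tetramethyl-1,4,4a,5,6,7,8,8a-octahydronaphthalen-1-yl]ethyl}dihydrofuran-2(3H)-one
Conditions: H2 (100 atm), Ru(OAc)2[(R)-BINAP] (1 mol %), CH2Cl2/MeOH, 50 °C
Reagents that add atoms: none
Why: Noyori asymmetric hydrogenation: the lactone carbonyl binds ruthenium and the BINAP ligand selects the alkene face, which sets C13 as S; the unfunctionalised trisubstituted C7=C8 alkene is not reduced by this catalyst.

**Step 11**
Reactants: 21 lactone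
Product: 23 methyl (2S)-4-hydroxy-2-{2-[(1S,4aS,8aS)-2,5,5,8a-tetramethyl-1,4,4a,5,6,7,8,8a-octahydronaphthalen-1-yl]ethyl}butanoate, via potassium carboxylate 22 (not isolated)
Conditions: KOH (1.0 equiv), MeOH/H2O, 25 °C; evaporate; MeI, DMF, 0 → 25 °C
Reagents that add atoms: potassium hydroxide, [K+].[OH-]; iodomethane, CI
Why: Saponification opens the lactone and SN2 O-methylation of the carboxylate under non-acidic conditions should give the hydroxy ester, which is used at once so that it cannot relactonise; C13 is not enolised by one equivalent of hydroxide at room temperature.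

**Step 12**
Reactants: 23 hydroxy ester; 24 phenylpropiolic acid
Product: 25 methyl (2S)-4-[(3-phenylprop-2-ynoyl)oxy]-2-{2-[(1S,4aS,8aS)-2,5,5,8a-tetramethyl-1,4,4a,5,6,7,8,8a-octahydronaphthalen-1-yl]ethyl}butanoate
Conditions: DCC, DMAP (cat.), CH2Cl2, 0 °C
Reagents that add atoms: none
Why: Steglich esterification of the primary alcohol is fast at 0 °C and should outrun lactonisation; the alkynoate is a configurationally safe precursor of the Z-cinnamate.

**Step 13**
Reactants: 25 phenylpropiolate
Product: 26 target, methyl (2S)-4-{[(2Z)-3-phenylprop-2-enoyl]oxy}-2-{2-[(1S,4aS,8aS)-2,5,5,8a-tetramethyl-1,4,4a,5,6,7,8,8a-octahydronaphthalen-1-yl]ethyl}butanoate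
Conditions: H2 (1 atm), Pd/CaCO3 poisoned with Pb(OAc)2 (Lindlar catalyst), quinoline, EtOAc, 25 °C
Reagents that add atoms: none
Why: Lindlar semihydrogenation adds hydrogen syn to the alkyne and should give the Z-cinnamate; the trisubstituted ring alkene and the esters do not react.

**Compound list**

1 | mesityl oxide (4-methylpent-3-en-2-one) | CC(=O)C=C(C)C | starting material
2 | allyltrimethylsilane | C=CC[Si](C)(C)C | starting material
3 | 4,4-dimethylhept-6-en-2-one | CC(=O)CC(C)(C)CC=C | intermediate
4 | 2-(2,2-dimethylpent-4-en-1-yl)-2-methyl-1,3-dioxolane | CC1(CC(C)(C)CC=C)OCCO1 | intermediate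
5 | pentane-2,4-dione | CC(=O)CC(C)=O | starting material
6 | allyl bromide | C=CCBr | starting material
7 | 3-(prop-2-en-1-yl)pentane-2,4-dione | CC(=O)C(CC=C)C(C)=O | intermediate
8 | (2E)-4-oxo-3-(prop-2-en-1-yl)pent-2-en-2-yl trifluoromethanesulfonate | CC(=O)/C(CC=C)=C(\C)OS(=O)(=O)C(F)(F)F | intermediate
9 | 9-borabicyclo[3.3.1]nonane (9-BBN) | B1C2CCCC1CCC2 | starting material
10 | 9-[4,4-dimethyl-5-(2-methyl-1,3-dioxolan-2-yl)pentyl]-9-borabicyclo[3.3.1]nonane (not isolated) | CC1(CC(C)(C)CCCB2C3CCCC2CCC3)OCCO1 | intermediate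
11 | (3E)-4,8,8-trimethyl-9-(2-methyl-1,3-dioxolan-2-yl)-3-(prop-2-en-1-yl)non-3-en-2-one | CC(=O)/C(CC=C)=C(\C)CCCC(C)(C)CC1(C)OCCO1 | intermediate
12 | (3E)-4,8,8-trimethyl-3-(prop-2-en-1-yl)undec-3-ene-2,10-dione | CC(=O)/C(CC=C)=C(\C)CCCC(C)(C)CC(C)=O | intermediate
13 | (R)-1-phenylethylamine | C[C@@H](N)c1ccccc1 | starting material
14 | C6 ketimine of 12 with (R)-1-phenylethylamine (not isolated) | CC(=O)/C(CC=C)=C(\C)CCCC(C)(C)CC(C)=N[C@H](C)c1ccccc1 | intermediate
15 | (3R)-3-[(1S)-1,3,3-trimethyl-2-{N-[(1R)-1-phenylethyl]ethanimidoyl}cyclohexyl]hex-5-en-2-one, C5 epimers in equilibrium (not isolated) | C=CC[C@@H](C(C)=O)[C@@]1(C)CCCC(C)(C)C1C(C)=N[C@H](C)c1ccccc1 | intermediate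
16 | N-[(1R)-1-phenylethyl]imine of enone 17, trans-fused (not isolated) | C=CC[C@H]1C(C)=CC(=N[C@H](C)c2ccccc2)[C@H]2C(C)(C)CCC[C@]12C | intermediate
17 | (4S,4aR,8aS)-3,4a,8,8-tetramethyl-4-(prop-2-en-1-yl)-4a,5,6,7,8,8a-hexahydronaphthalen-1(4H)-one (trans-fused; 5α-H, 9α-H, 10β-CH3) | C=CC[C@H]1C(C)=CC(=O)[C@H]2C(C)(C)CCC[C@]12C | intermediate
18 | (1S,4aS,8aS)-2,5,5,8a-tetramethyl-1-(prop-2-en-1-yl)-1,4,4a,5,6,7,8,8a-octahydronaphthalene | C=CC[C@H]1C(C)=CC[C@H]2C(C)(C)CCC[C@]12C | intermediate
19 | α-methylene-γ-butyrolactone (3-methylidenedihydrofuran-2(3H)-one) | C=C1CCOC1=O | starting material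
20 | (3E)-3-{2-[(1S,4aS,8aS)-2,5,5,8a-tetramethyl-1,4,4a,5,6,7,8,8a-octahydronaphthalen-1-yl]ethylidene}dihydrofuran-2(3H)-one | O=C1OCC/C1=C\C[C@H]1C(C)=CC[C@H]2C(C)(C)CCC[C@]12C | intermediate
21 | (3S)-3-{2-[(1S,4aS,8aS)-2,5,5,8a-tetramethyl-1,4,4a,5,6,7,8,8a-octahydronaphthalen-1-yl]ethyl}dihydrofuran-2(3H)-one | O=C1OCC[C@@H]1CC[C@H]1C(C)=CC[C@H]2C(C)(C)CCC[C@]12C | intermediate
22 | potassium (2S)-4-hydroxy-2-{2-[(1S,4aS,8aS)-2,5,5,8a-tetramethyl-1,4,4a,5,6,7,8,8a-octahydronaphthalen-1-yl]ethyl}butanoate (not isolated) | [K+].[O-]C(=O)[C@H](CCO)CC[C@H]1C(C)=CC[C@H]2C(C)(C)CCC[C@]12C | intermediate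
23 | methyl (2S)-4-hydroxy-2-{2-[(1S,4aS,8aS)-2,5,5,8a-tetramethyl-1,4,4a,5,6,7,8,8a-octahydronaphthalen-1-yl]ethyl}butanoate | COC(=O)[C@H](CCO)CC[C@H]1C(C)=CC[C@H]2C(C)(C)CCC[C@]12C | intermediate
24 | phenylpropiolic acid | OC(=O)C#Cc1ccccc1 | starting material
25 | methyl (2S)-4-[(3-phenylprop-2-ynoyl)oxy]-2-{2-[(1S,4aS,8aS)-2,5,5,8a-tetramethyl-1,4,4a,5,6,7,8,8a-octahydronaphthalen-1-yl]ethyl}butanoate | COC(=O)[C@H](CCOC(=O)C#Cc1ccccc1)CC[C@H]1C(C)=CC[C@H]2C(C)(C)CCC[C@]12C | intermediate
26 | methyl (2S)-4-{[(2Z)-3-phenylprop-2-enoyl]oxy}-2-{2-[(1S,4aS,8aS)-2,5,5,8a-tetramethyl-1,4,4a,5,6,7,8,8a-octahydronaphthalen-1-yl]ethyl}butanoate | COC(=O)[C@H](CCOC(=O)/C=C\c1ccccc1)CC[C@H]1C(C)=CC[C@H]2C(C)(C)CCC[C@]12C | target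

**Step count and risks**

Total step count: 13. Longest linear sequence: 11 steps (steps 1, 2 and 5–13, or steps 3–13).

Step 7 (Proposed new method) is the most likely to fail. The enamine may add too slowly to the hindered tetrasubstituted enone, the amine may condense at the enone carbonyl, facial control by the auxiliary may be incomplete, and C9 may epimerise through the dienamine of the product or through E/Z isomerisation of 12 before ring closure. The fallback uses known chemistry, sets out from 12 and comes back at 18. Acid-catalysed Michael addition/aldol condensation (p-TsOH, toluene, reflux, water separator) should give the racemic bicyclic enone F1. Luche reduction (NaBH4, CeCl3·7H2O, MeOH), with hydride entering from the α-face, should give the racemic 6β-allylic alcohol F2. Acylation with (1S)-camphanic chloride in pyridine and separation of the diastereomers by crystallisation or chromatography (which also removes any C9 epimer) should give the camphanate of the natural series F3. LiAlH4 followed by AlCl3 in Et2O then cleaves the ester and hydrogenolyses the allylic C–O bond to 18.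

Step 8 is the second risk. Hydride may be delivered to the tertiary terminus C8, which moves the alkene to C6=C7, or the allyl cation may lose a proton to a diene. The fallback sets out from 17 and comes back at 18. Luche reduction should give the 6β-allylic alcohol F4; phosphorylation with diethyl chlorophosphate (pyridine, DMAP) the allylic diethyl phosphate F5; and reductive cleavage with Li in liquid NH3/THF with t-BuOH should give 18, because the allyl anion is protonated at the less substituted terminus C6 and the isolated alkenes are not reduced.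

Step 5 is the third risk. The vinylogous acyl triflate may be hydrolysed by the aqueous base, transmetalation to the fully substituted carbon may be slower than protodeboronation, and the alkene geometry may leak. The fallback sets out from 4 and 8 and comes back at 11. Hydroboration of 4 with 9-BBN (through alkylborane 10) and oxidation (NaOH, H2O2) should give the primary alcohol F6; iodination (I2, PPh3, imidazole) the primary iodide F7; zinc insertion (Zn dust, LiCl, THF) the alkylzinc iodide F8; and base-free Negishi coupling of F8 with 8 (Pd(PPh3)4, THF) should give 11 with retention of the alkene geometry.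

**Further compounds**

F1 | step 7 | racemic bicyclic enone (17 and its mirror image) | C=CC[C@H]1C(C)=CC(=O)[C@H]2C(C)(C)CCC[C@]12C.C=CC[C@@H]1C(C)=CC(=O)[C@@H]2C(C)(C)CCC[C@@]12C
F2 | step 7 | racemic 6β-allylic alcohol (hydroxyl cis to the angular methyl) | C=CC[C@H]1C(C)=C[C@@H](O)[C@H]2C(C)(C)CCC[C@]12C.C=CC[C@@H]1C(C)=C[C@H](O)[C@@H]2C(C)(C)CCC[C@@]12C
F3 | step 7 | (1S)-camphanate of the 6β-allylic alcohol of the natural series | C=CC[C@H]1C(C)=C[C@@H](OC(=O)[C@@]34CC[C@@](C)(C(=O)O3)C4(C)C)[C@H]2C(C)(C)CCC[C@]12C
F4 | step 8 | 6β-allylic alcohol from 17 (single enantiomer) | C=CC[C@H]1C(C)=C[C@@H](O)[C@H]2C(C)(C)CCC[C@]12C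
F5 | step 8 | allylic diethyl phosphate of F4 | C=CC[C@H]1C(C)=C[C@@H](OP(=O)(OCC)OCC)[C@H]2C(C)(C)CCC[C@]12C
F6 | step 5 | 4,4-dimethyl-5-(2-methyl-1,3-dioxolan-2-yl)pentan-1-ol | CC1(CC(C)(C)CCCO)OCCO1
F7 | step 5 | 2-(5-iodo-2,2-dimethylpentyl)-2-methyl-1,3-dioxolane | CC1(CC(C)(C)CCCI)OCCO1
F8 | step 5 | [4,4-dimethyl-5-(2-methyl-1,3-dioxolan-2-yl)pentyl]zinc iodide | CC1(CC(C)(C)CCC[Zn]I)OCCO1
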